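The vessel is closed and stirred at one temperature and every reading is of substrate, so your hunch of order one in both substrate and partner has to be tried on how fast substrate falls.

| flask | substrate | partner | target | time |
|---|---|---|---|---|
| south-west | 200 mM | 240 mM |  |  |
| south-east | 300 mM | 240 mM |  |  |
| west | 200 mM | 240 mM | 60.0 mM |  |
| east | 200 mM | 480 mM |  |  |
| north | 400 mM | 120 mM |  | 87 h |

| south-west run: time / h | south-west run: [substrate] / mM | south-east run: time / h | south-east run: [substrate] / mM | west run: time / h | west run: [substrate] / mM | east run: time / h | east run: [substrate] / mM |
|---|---|---|---|---|---|---|---|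
| 3.5 | 175.0 | 3.5 | 264.5 | 3.5 | 165.2 | 3.5 | 145.1 |
| 5.5 | 162.8 | 5.5 | 241.5 | 5.5 | 153.6 | 5.5 | 116.6 |
| 8.7 | 140.6 | 8.7 | 215.6 | 8.7 | 131.8 | 8.7 | 90.4 |
| 14 | 116.6 | 14 | 182.4 | 14 | 103.1 | 14 | 48.6 |
| 22 | 89.0 | 22 | 145.7 | 22 | 78.3 | 22 | 23.6 |
| 35 | 63.8 | 35 | 109.8 | 35 | 52.8 | 35 | 5.8 |
| 55 | 39.5 | 55 | 80.7 | 55 | 26.9 | 55 | 2.3 |
| 87 | 16.7 | 87 | 72.0 | 87 | 14.8 | 87 | 0 |

(scatter of a reading: 2 mM)

- order of the initial rate in [substrate], near the charge of the south-west run, the rate being that where two percent of its substrate are target (one fixed amount of target, the same in the runs compared)
- order of the initial rate in [partner], near the charge of the south-west run, the rate being that where two percent of its substrate are target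
- substrate in the north run at 87 h, as a share of the substrate charged

- Overall: substrate + partner -> target.
- Constant volume, constant temperature.
- What is held in complexes is read along with the free species.
- "The second partner" is partner.
- An order is taken over about fifteen percent of the charge, up and down.

Added target matters: by 3.5 h the west run has lost 34.8 mM, more than the 25.0 mM of the south-west run. So I compare runs over nearly equal amounts turned. My quick number is the log-ratio order: the base-ten logarithm of the ratio of two mean rates, divided by that of the ratio of two charges.

The east run loses 54.9 mM in 3.5 h, and the south-west run loses 59.4 mM in 8.7 h. That gives mean rates of 15.7 mM/h and 6.83 mM/h. Their logarithm ratio over the doubling of partner reads 1.20, a mean over that stretch and not a value at the two percent asked, and the scatter moves it by about 0.0716. The south-east run, losing 58.5 mM in 5.5 h, gives 1.09 for substrate.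

In the north run partner is the limiting reagent, 120 mM against 400 mM of substrate, so the floor is 70.0%. The south-east run, also charged with less partner than substrate, reads 12.0 mM above its own floor at 87 h; I take that as a guide and commit to just above that 70.0%.

The forecast gives 0.93 for the substrate order, 1.05 for the partner order and 70.4% for the north run, and says “target accelerates the reaction mildly”. We part on the orders: both of its orders are lower than mine.

The flask gives an order of 1.0 in substrate, an order of 1.3 in partner, and 70.1% of the charged substrate left in the north run at 87 h.

    2 partner ⇌ reagent dimer, settled at all times (7.310 /M)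
    substrate + reagent dimer → target + partner (0.5760 /M/h)
    substrate + partner + target → 2 target (1.944 /M²/h)

Where target made equals two percent of the south-west charge, the east run goes 2.3 times as fast as the south-west run. Now I carry 1.20 to the south-east run, whose rate at that point is 12 mM/h. Scaling it to the east charge, with substrate at the flask's order and partner at 1.20, gives 18.3 mM/h, and the east run's rate there is 19 mM/h.

The numbers in the tables are calculated with made-up constants; noise was put on by code.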